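## Analysis of the target

Compound 16 is the ester of α-linolenic acid with a monocyclic C20 diterpene alcohol. The acyl part runs from C1′ to C18′, with Z alkenes at C9′, C12′ and C15′ separated by the doubly allylic methylenes C11′ and C14′.

The alcohol part is numbered like geranylgeraniol, and the same atom numbers are used for all intermediates. C1 is the OCH2 carbon. The chain holds E-trisubstituted alkenes at C2=C3 and C6=C7 and ends at C9. Ring A is the cyclohexene C10–C11–C12–C13–C14–C15, with one methyl group on C11 and two on C15.

The only stereocentre is C10 (S). It is a ring CH that carries C9 and sits between the sp2 carbon C11 and the quaternary carbon C15.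

The plan rests on the allyl triad C10(H)–C11(CH3)=C12(H) of ring A. The stereocentre is one end of a three-carbon allyl unit whose other end, C12, is an open ring CH beside the methylene C13.

The synthesis is hard for three linked reasons:
- The C9–C10 bond lies next to a quaternary carbon.
- C10 has no heteroatom or carbonyl neighbour through which it could be set.
- The alkene must stay at C11=C12. A shift to C10=C11 erases the stereocentre, and a shift to the exocyclic position gives an isomer that is hard to remove.

Acid is excluded once chain and ring are joined, because protonation of any trisubstituted alkene starts cyclisation or migration. The skipped triene is prone to autoxidation, base-induced conjugation and hydroboration, and the primary allylic ester at C1 can ionise. The acyl group therefore has to come last.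

## Retrosynthetic reasoning

**Ester bond O–C1′.** 16 is cut into alcohol 14 and acid 15. The triene of 15 would not survive allylic oxidation, ylide base or hydroboration. The forward reaction only has to acylate a primary allylic alcohol under neutral conditions. 14 is carried as its silyl ether 13, because the C1 oxygen must be inert to ylide, borane and copper and must not become a second allylic leaving group.

**Bond C9–C10, with allylic transposition (key disconnection).** 13 is cut between chain and ring. At the same time the ring alkene is moved back from C11=C12 to C10=C11 and an oxygen leaving group is placed on C12. This gives allylic phosphate 11 and primary alkylborane 12.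

The cut is made here and not at the easier C8–C9 bond because only here does one bond formation answer all three problems of ring A:
- C10 is the γ end of the allyl triad, so the hindered bond is made by a reaction that is electronically steered to that end.
- The configuration of C10 is copied from C12, a carbinol carbon, which is the easiest kind of stereocentre to set.
- The position of the alkene follows from the mechanism, so the problem of endocyclic, tetrasubstituted and exocyclic isomers never arises.

The forward reaction has to enforce γ attack beside C15 and a clean anti 1,3-transfer. Its two precursors are each three steps from bulk chemicals.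

**Bonds B–C9 and H–C8.** 12 goes back to triene 5. C8=C9 is the only monosubstituted alkene of 5, so the nucleophile is made in the coupling flask without a halide or a separate organometallic step.

**Bond C8=C9 and the oxygen on C8.** 5 is cut to enal 4 by a methylenation, which adds the single missing carbon C9. 4 goes back through allylic alcohol 3 to silyl ether 2 and to geraniol 1. C1–C8 and both E alkenes are bought with 1.

**Bonds P–O and C12–H.** 11 goes back to alcohol 10, and 10 to the flat enone 9. The forward reaction is a catalyst-controlled 1,2-reduction. The C11 methyl group makes the two flanks of the carbonyl group clearly different in size.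

**Bonds C14–C15 and C10=C11.** 9 is cut into aldehyde 6 and enone 7 through keto aldehyde 8 (Michael addition, then aldol condensation). After the Michael step the aldehyde carbon has no α-hydrogen, and only one enolisation gives a six-membered ring, so one product is possible.

## Alternatives that were turned down

**Alternative 1:** the textbook cut, C8–C9.

The lithiated sulfone ({[(1S)-2,6,6-trimethylcyclohex-2-en-1-yl]methyl}sulfonyl)benzene A2 would be alkylated by (2E,6E)-8-bromo-3,7-dimethylocta-2,6-dien-1-yl acetate A3. This gives the C9 sulfone A4, which is desulfonylated, deacetylated and esterified. A2 would come from acid cyclisation of geranyl phenyl sulfone A1.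

It was turned down because the coupling builds an unhindered allyl–alkyl bond and none of the hard features. Stereocentre and ring alkene must already be present in A2. The cyclisation of A1 runs through a free C11 cation, which has no facial bias and three different protons to lose. A2 would therefore have to be separated from its alkene isomers and resolved, with loss of half the material. The sulfonyl group is put on and taken off again without building anything, and the sequence is clearly longer.

**Alternative 2:** the biosynthetic cut, C10–C15.

Geranylgeranyl α-linolenate A5 would undergo proton-initiated cyclisation by a chiral Brønsted acid, for example a binaphthol–SnCl4 complex. The sequence is protonation at C14, attack of C10 on C15, and loss of a proton from C12. It would reach 16 in two steps and was weighed most seriously.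

It was turned down because nothing in A5 secures any of the four selectivities the step needs:
- Four trisubstituted alkenes compete for the proton.
- The C11 cation lies within bonding distance of C6=C7, which closes the second ring faster than any external base removes a proton.
- Proton loss can occur at C10, at C12 or at the methyl group.
- Facial control rests on the reagent alone.

A stop group can be built in. An example is a phenylsulfonyl group on C8 as in A6, which destabilises the C7 cation. A6, however, costs about as many steps as the whole route below, adds a removal step, and still leaves the site of proton loss open.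

**Alternative 3:** the same bond C9–C10, made by catalytic asymmetric conjugate addition.

A C9 nucleophile drawn from 5 would be added to enone 9 with a chiral copper catalyst. The enolate would be trapped as the enol triflate A7, and A7 would be reduced to 13 with Pd(OAc)2, PPh3 and formic acid.

It was turned down because 9 is substituted at the α-carbon C11 and neopentyl at the β-carbon C10. Both features slow the binding of copper and blur the facial discrimination, which in this reaction class relies on an open α-CH. The catalyst would meet its worst substrate, whereas carbonyl reduction of the same enone meets one of its best. Triflation of a zinc or zirconium enolate and the later reduction add operations that the transposing coupling does not need.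

Key step: step 7

Assumption: the descriptor [C@@H] at ring carbon C10 of the given SMILES is read as the S configuration, and all intermediates are drawn accordingly.

## Route

Step 1
Reactants: 1 geraniol, (2E)-3,7-dimethylocta-2,6-dien-1-ol
Product: 2 tert-butyl{[(2E)-3,7-dimethylocta-2,6-dien-1-yl]oxy}dimethylsilane
Conditions: TBSCl, imidazole, CH2Cl2, 0 °C to rt
Reagents that add atoms: tert-butyldimethylsilyl chloride, CC(C)(C)[Si](C)(C)Cl
Why: Standard silylation of a primary alcohol; the silyl ether is inert to SeO2, ylide, borane and copper and, unlike an acetate, is no allylic leaving group.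

Step 2
Reactants: 2 tert-butyl{[(2E)-3,7-dimethylocta-2,6-dien-1-yl]oxy}dimethylsilane
Product: 4 (2E,6E)-8-{[tert-butyl(dimethyl)silyl]oxy}-2,6-dimethylocta-2,6-dienal, via allylic alcohol 3 (not isolated)
Conditions: SeO2 (10 mol %), t-BuOOH, salicylic acid (10 mol %), CH2Cl2, 0 °C to rt; then MnO2, CH2Cl2, rt (on the crude mixture)
Reagents that add atoms: tert-butyl hydroperoxide, CC(C)(C)OO; selenium dioxide, O=[Se]=O (relays the oxygen atom)
Why: Riley oxidation: ene reaction and [2,3]-shift at the more electron-rich C6=C7 alkene oxidise the methyl group trans to the chain (C8) and keep the E geometry, while C2=C3 is deactivated by the allylic oxygen. MnO2 then takes alcohol 3 and any aldehyde already formed to the single compound 4.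

Step 3
Reactants: 4 (2E,6E)-8-{[tert-butyl(dimethyl)silyl]oxy}-2,6-dimethylocta-2,6-dienal
Product: 5 tert-butyl{[(2E,6E)-3,7-dimethylnona-2,6,8-trien-1-yl]oxy}dimethylsilane
Conditions: Ph3PCH3Br, KOt-Bu, THF, 0 °C; then 4, −78 °C to 0 °C
Reagents that add atoms: methyltriphenylphosphonium bromide, C[P+](c1ccccc1)(c1ccccc1)c1ccccc1.[Br-]
Why: Wittig methylenation of an enal adds C9 by 1,2-attack and does not touch the C6=C7 geometry or the silyl ether.

Step 4
Reactants: 6 isobutyraldehyde (2-methylpropanal); 7 ethyl vinyl ketone (pent-1-en-3-one)
Product: 9 2,4,4-trimethylcyclohex-2-en-1-one, via keto aldehyde 8 (not isolated)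
Conditions: H2SO4 (cat.), toluene, reflux, Dean–Stark trap
Reagents that add atoms: none
Why: Acid-catalysed Robinson-type annulation: the enol of 6 adds to 7 (bond C14–C15), and 8 closes by aldol condensation between the ethyl CH2 group and the non-enolisable aldehyde (bond C10=C11). The other enolisation would give a four-membered ring, so only 9 can form.

Step 5
Reactants: 9 2,4,4-trimethylcyclohex-2-en-1-one
Product: 10 (1S)-2,4,4-trimethylcyclohex-2-en-1-ol
Conditions: (3aR)-1-methyl-3,3-diphenyltetrahydro-1H,3H-pyrrolo[1,2-c][1,3,2]oxazaborole (10 mol %), BH3·SMe2, THF, −20 °C; then MeOH, aqueous work-up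
Reagents that add atoms: none
Why: Corey–Bakshi–Shibata reduction; the C(CH3)=CH flank acts as the large group and the CH2 flank as the small one, so the (R)-configured catalyst should deliver hydride to the face that gives the (S)-carbinol at C12. α-Substituted cyclic enones are among the best substrates of this reaction, and 1,2-reduction is the normal course.

Step 6
Reactants: 10 (1S)-2,4,4-trimethylcyclohex-2-en-1-ol
Product: 11 diethyl (1S)-2,4,4-trimethylcyclohex-2-en-1-yl phosphate
Conditions: ClP(O)(OEt)2, pyridine, DMAP (cat.), CH2Cl2, 0 °C
Reagents that add atoms: diethyl chlorophosphate, CCOP(=O)(Cl)OCC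
Why: O-Phosphorylation forms the P–O bond only, so the C12–O stereocentre is kept; the product is passed through deactivated silica and used at once.

Step 7
Reactants: 5 tert-butyl{[(2E,6E)-3,7-dimethylnona-2,6,8-trien-1-yl]oxy}dimethylsilane; 11 diethyl (1S)-2,4,4-trimethylcyclohex-2-en-1-yl phosphate
Product: 13 tert-butyl({(2E,6E)-3,7-dimethyl-9-[(1S)-2,6,6-trimethylcyclohex-2-en-1-yl]nona-2,6-dien-1-yl}oxy)dimethylsilane, via alkylborane 12 (not isolated)
Conditions: 5 (slight excess), 9-borabicyclo[3.3.1]nonane (9-BBN-H) dimer, THF, 0 °C to rt; then KOt-Bu, CuOAc (10 mol %), 11, THF, rt to 50 °C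
Reagents that add atoms: none
Why: 9-BBN-H adds only to the monosubstituted C8=C9 bond of 5 and puts boron on the terminal C9, since the trisubstituted C2=C3 and C6=C7 bonds react far more slowly, and gives 12. tert-Butoxide quaternises the boron of 12 and passes the C9 alkyl group to monovalent copper; the alkylcopper binds the C10=C11 bond of 11 on the face opposite to the phosphate, expels the phosphate by oxidative addition at C10 (SN2′), and the trivalent σ-allylcopper formed collapses by reductive elimination to the C9–C10 bond while the alkene moves to C11=C12. The closest known reaction type is the copper-catalysed, γ-selective and 1,3-anti stereospecific allyl–alkyl coupling of alkyl-9-BBN reagents with secondary allylic phosphates; the anti-SN2′ alkylation of 2-substituted cyclohex-2-enyl phosphates by zinc–copper reagents is its stoichiometric relative. No ring is closed: the step joins the C1–C9 chain to ring A. The one new stereocentre, C10, is controlled by the C12–O stereocentre of 11, because the C11 methyl group pushes the phosphate into the pseudoaxial position (allylic 1,2-strain), where the C–O bond overlaps with the π bond, and attack anti to it turns (S)-C12 into (S)-C10. The selectivity needed is γ attack (C10) over α attack (C12) although C10 is flanked by the quaternary C15; it is secured by the heteroleptic alkylcopper species, whose σ-allyl intermediate eliminates faster than it equilibrates to the π-allyl form, and by a leaving group that does not ionise on its own in a basic, aprotic medium. That organocopper reagents do bond to a ring CH beside a gem-dimethyl carbon is known from conjugate additions to 4,4-dimethylcyclohex-2-enone. The silyl ether at C1 is no leaving group for copper, so the second allylic C–O bond of the molecule stays untouched.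

Step 8
Reactants: 13 tert-butyl({(2E,6E)-3,7-dimethyl-9-[(1S)-2,6,6-trimethylcyclohex-2-en-1-yl]nona-2,6-dien-1-yl}oxy)dimethylsilane
Product: 14 (2E,6E)-3,7-dimethyl-9-[(1S)-2,6,6-trimethylcyclohex-2-en-1-yl]nona-2,6-dien-1-ol
Conditions: Bu4NF, THF, 0 °C to rt
Reagents that add atoms: none
Why: Fluoride cleaves the Si–O bond without acid, so no alkene migrates or cyclises and C10 is not touched.

Step 9
Reactants: 14 (2E,6E)-3,7-dimethyl-9-[(1S)-2,6,6-trimethylcyclohex-2-en-1-yl]nona-2,6-dien-1-ol; 15 α-linolenic acid, (9Z,12Z,15Z)-octadeca-9,12,15-trienoic acid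
Product: 16 (2E,6E)-3,7-dimethyl-9-[(1S)-2,6,6-trimethylcyclohex-2-en-1-yl]nona-2,6-dien-1-yl (9Z,12Z,15Z)-octadeca-9,12,15-trienoate
Conditions: DCC, DMAP (cat.), CH2Cl2, 0 °C to rt, argon, dark
Reagents that add atoms: none
Why: Steglich esterification activates the acid and not the allylic alcohol, so C1 does not ionise. The neutral, cold and oxygen-free medium leaves the three Z alkenes and the doubly allylic methylenes unchanged.

## Compound list

1 | geraniol, (2E)-3,7-dimethylocta-2,6-dien-1-ol | CC(C)=CCC/C(C)=C/CO | starting material
2 | tert-butyl{[(2E)-3,7-dimethylocta-2,6-dien-1-yl]oxy}dimethylsilane | CC(C)(C)[Si](C)(C)OC/C=C(\C)CCC=C(C)C | intermediate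
3 | (2E,6E)-8-{[tert-butyl(dimethyl)silyl]oxy}-2,6-dimethylocta-2,6-dien-1-ol | CC(C)(C)[Si](C)(C)OC/C=C(\C)CC/C=C(\C)CO | intermediate
4 | (2E,6E)-8-{[tert-butyl(dimethyl)silyl]oxy}-2,6-dimethylocta-2,6-dienal | CC(C)(C)[Si](C)(C)OC/C=C(\C)CC/C=C(\C)C=O | intermediate
5 | tert-butyl{[(2E,6E)-3,7-dimethylnona-2,6,8-trien-1-yl]oxy}dimethylsilane | CC(C)(C)[Si](C)(C)OC/C=C(\C)CC/C=C(\C)C=C | intermediate
6 | isobutyraldehyde (2-methylpropanal) | CC(C)C=O | starting material
7 | ethyl vinyl ketone (pent-1-en-3-one) | CCC(=O)C=C | starting material
8 | 2,2-dimethyl-5-oxoheptanal | CCC(=O)CCC(C)(C)C=O | intermediate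
9 | 2,4,4-trimethylcyclohex-2-en-1-one | CC1=CC(C)(C)CCC1=O | intermediate
10 | (1S)-2,4,4-trimethylcyclohex-2-en-1-ol | O[C@H]1CCC(C)(C)C=C1C | intermediate
11 | diethyl (1S)-2,4,4-trimethylcyclohex-2-en-1-yl phosphate | CCOP(=O)(OCC)O[C@H]1CCC(C)(C)C=C1C | intermediate
12 | 9-[(3E,7E)-9-{[tert-butyl(dimethyl)silyl]oxy}-3,7-dimethylnona-3,7-dien-1-yl]-9-borabicyclo[3.3.1]nonane | CC(C)(C)[Si](C)(C)OC/C=C(\C)CC/C=C(\C)CCB1C2CCCC1CCC2 | intermediate
13 | tert-butyl({(2E,6E)-3,7-dimethyl-9-[(1S)-2,6,6-trimethylcyclohex-2-en-1-yl]nona-2,6-dien-1-yl}oxy)dimethylsilane | CC(C)(C)[Si](C)(C)OC/C=C(\C)CC/C=C(\C)CC[C@@H]1C(C)=CCCC1(C)C | intermediate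
14 | (2E,6E)-3,7-dimethyl-9-[(1S)-2,6,6-trimethylcyclohex-2-en-1-yl]nona-2,6-dien-1-ol | OC/C=C(\C)CC/C=C(\C)CC[C@@H]1C(C)=CCCC1(C)C | intermediate
15 | α-linolenic acid, (9Z,12Z,15Z)-octadeca-9,12,15-trienoic acid | CC/C=C\C/C=C\C/C=C\CCCCCCCC(=O)O | starting material
16 | (2E,6E)-3,7-dimethyl-9-[(1S)-2,6,6-trimethylcyclohex-2-en-1-yl]nona-2,6-dien-1-yl (9Z,12Z,15Z)-octadeca-9,12,15-trienoate | CC/C=C\C/C=C\C/C=C\CCCCCCCC(=O)OC/C=C(\C)CC/C=C(\C)CC[C@@H]1C(C)=CCCC1(C)C | target

## Step count and least certain steps

Total step count: 9.
Longest linear sequence: 6 steps (steps 1, 2, 3, 7, 8 and 9, from geraniol 1). The ring branch (steps 4, 5 and 6) joins at step 7.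

**Step 7 (key step).**

What may go wrong:
- Bonding of copper to C10 may be slowed by the two methyl groups on C15.
- The trivalent allylcopper intermediate may then have time to equilibrate and couple at the open C12 end, with loss of γ-selectivity.
- Alternatively, the phosphate may be lost by elimination.
- The anti course of this coupling type responds to the alkoxide and the solvent, so partial syn delivery would lower the enantiomeric purity.

Fallback: the C9–C10 bond is made intramolecularly by an Ireland–Claisen rearrangement. This is the standard answer to a hindered allylic terminus. It delivers carbon to C10 from the face of the C12–O bond, so the other enantiomer of the carbinol is needed. The fallback sets out from 9 and 3 and comes back at 13.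

Reduction of 9 as in step 5, but with the (3aS)-configured oxazaborolidine, gives (1R)-2,4,4-trimethylcyclohex-2-en-1-ol F1. Ac2O and pyridine turn it into (1R)-2,4,4-trimethylcyclohex-2-en-1-yl acetate F2. Alcohol 3, isolated after the SeO2 stage of step 2, is converted by an Appel reaction (CBr4, PPh3) into {[(2E,6E)-8-bromo-3,7-dimethylocta-2,6-dien-1-yl]oxy}(tert-butyl)dimethylsilane F3.

The lithium enolate of F2 (LDA, THF, DMPU, −78 °C) is alkylated by F3 to (1R)-2,4,4-trimethylcyclohex-2-en-1-yl (4E,8E)-10-{[tert-butyl(dimethyl)silyl]oxy}-4,8-dimethyldeca-4,8-dienoate F4. F4 is enolised and silylated in the flask (LDA, Me3SiCl, THF, −78 °C) and rearranges on warming. Mild acidic work-up gives (4E,8E)-10-{[tert-butyl(dimethyl)silyl]oxy}-4,8-dimethyl-2-[(1S)-2,6,6-trimethylcyclohex-2-en-1-yl]deca-4,8-dienoic acid F5. The configuration at its carboxyl-bearing carbon does not matter.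

1-Hydroxypyridine-2(1H)-thione and DCC give the 2-thioxopyridin-1(2H)-yl ester of this acid F6. Barton decarboxylation (t-BuSH, visible light, toluene) replaces the carboxyl group on C9 by hydrogen and gives 13.

**Step 6.**

What may go wrong: the phosphate of a secondary allylic alcohol with a methyl group on the central allyl carbon may ionise on silica or on storage, which would erode the configuration at C12. It may also eliminate towards C13.

Fallback: a bench-stable carboxylate is used that becomes a leaving group only when it is chelated, together with a stoichiometric magnesium cuprate in place of the catalytic boron-to-copper relay. The fallback sets out from 10 and 12 and comes back at 13.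

Picolinic acid, DCC and DMAP turn 10 into (1S)-2,4,4-trimethylcyclohex-2-en-1-yl pyridine-2-carboxylate F7. Borane 12 is oxidised (NaOH, H2O2) to (3E,7E)-9-{[tert-butyl(dimethyl)silyl]oxy}-3,7-dimethylnona-3,7-dien-1-ol F8. This is converted (CBr4, PPh3) into {[(2E,6E)-9-bromo-3,7-dimethylnona-2,6-dien-1-yl]oxy}(tert-butyl)dimethylsilane F9, and then (Mg, THF) into bromo[(3E,7E)-9-{[tert-butyl(dimethyl)silyl]oxy}-3,7-dimethylnona-3,7-dien-1-yl]magnesium F10. F10 with CuBr·SMe2 (THF, −40 °C to 0 °C) displaces the chelated picolinate of F7 in the anti-SN2′ sense and gives 13.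

**Step 2.**

What may go wrong: incomplete conversion, competing oxidation at the ring-distal allylic methylenes or at the C2=C3 alkene, and over-oxidation may keep the throughput of the chain branch low.

Fallback: the C6=C7 alkene is rebuilt instead of being oxidised at its methyl group. The fallback sets out from 2 and comes back at 4.

Epoxidation of the more electron-rich terminal alkene (mCPBA, CH2Cl2, −20 °C) gives racemic tert-butyl{[(2E)-5-(3,3-dimethyloxiran-2-yl)-3-methylpent-2-en-1-yl]oxy}dimethylsilane F11. Cleavage with H5IO6 (THF, water, 0 °C) gives (4E)-6-{[tert-butyl(dimethyl)silyl]oxy}-4-methylhex-4-enal F12. A Wittig reaction with the stabilised ylide 2-(triphenylphosphoranylidene)propanal (toluene, 80 °C) gives the E-enal 4.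

**Step 5.**

What may go wrong: uncatalysed background reduction, or insufficient discrimination of two flanks that are both ring carbons, may leave the enantiomeric purity of C12, and hence of C10, too low.

Fallback: enzymatic kinetic resolution replaces catalyst control. The fallback sets out from 9 and comes back at 10.

Luche reduction (NaBH4, CeCl3·7H2O, MeOH, 0 °C) gives racemic 2,4,4-trimethylcyclohex-2-en-1-ol F13. Candida antarctica lipase B and vinyl butanoate (methyl tert-butyl ether, rt) should acylate the R enantiomer, as expected from the usual size rule for secondary alcohols. This gives (1R)-2,4,4-trimethylcyclohex-2-en-1-yl butanoate F14 and leaves 10, which is separated by chromatography.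

## Further compounds

F1 | step 7 | (1R)-2,4,4-trimethylcyclohex-2-en-1-ol | O[C@@H]1CCC(C)(C)C=C1C
F2 | step 7 | (1R)-2,4,4-trimethylcyclohex-2-en-1-yl acetate | CC(=O)O[C@@H]1CCC(C)(C)C=C1C
F3 | step 7 | {[(2E,6E)-8-bromo-3,7-dimethylocta-2,6-dien-1-yl]oxy}(tert-butyl)dimethylsilane | CC(C)(C)[Si](C)(C)OC/C=C(\C)CC/C=C(\C)CBr
F4 | step 7 | (1R)-2,4,4-trimethylcyclohex-2-en-1-yl (4E,8E)-10-{[tert-butyl(dimethyl)silyl]oxy}-4,8-dimethyldeca-4,8-dienoate | CC(C)(C)[Si](C)(C)OC/C=C(\C)CC/C=C(\C)CCC(=O)O[C@@H]1CCC(C)(C)C=C1C
F5 | step 7 | (4E,8E)-10-{[tert-butyl(dimethyl)silyl]oxy}-4,8-dimethyl-2-[(1S)-2,6,6-trimethylcyclohex-2-en-1-yl]deca-4,8-dienoic acid | CC(C)(C)[Si](C)(C)OC/C=C(\C)CC/C=C(\C)CC(C(=O)O)[C@@H]1C(C)=CCCC1(C)C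
F6 | step 7 | 2-thioxopyridin-1(2H)-yl (4E,8E)-10-{[tert-butyl(dimethyl)silyl]oxy}-4,8-dimethyl-2-[(1S)-2,6,6-trimethylcyclohex-2-en-1-yl]deca-4,8-dienoate | CC(C)(C)[Si](C)(C)OC/C=C(\C)CC/C=C(\C)CC(C(=O)ON1C=CC=CC1=S)[C@@H]1C(C)=CCCC1(C)C
F7 | step 6 | (1S)-2,4,4-trimethylcyclohex-2-en-1-yl pyridine-2-carboxylate | O=C(O[C@H]1CCC(C)(C)C=C1C)c1ccccn1
F8 | step 6 | (3E,7E)-9-{[tert-butyl(dimethyl)silyl]oxy}-3,7-dimethylnona-3,7-dien-1-ol | CC(C)(C)[Si](C)(C)OC/C=C(\C)CC/C=C(\C)CCO
F9 | step 6 | {[(2E,6E)-9-bromo-3,7-dimethylnona-2,6-dien-1-yl]oxy}(tert-butyl)dimethylsilane | CC(C)(C)[Si](C)(C)OC/C=C(\C)CC/C=C(\C)CCBr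
F10 | step 6 | bromo[(3E,7E)-9-{[tert-butyl(dimethyl)silyl]oxy}-3,7-dimethylnona-3,7-dien-1-yl]magnesium | CC(C)(C)[Si](C)(C)OC/C=C(\C)CC/C=C(\C)CC[Mg]Br
F11 | step 2 | tert-butyl{[(2E)-5-(3,3-dimethyloxiran-2-yl)-3-methylpent-2-en-1-yl]oxy}dimethylsilane (racemic) | CC(C)(C)[Si](C)(C)OC/C=C(\C)CCC1OC1(C)C
F12 | step 2 | (4E)-6-{[tert-butyl(dimethyl)silyl]oxy}-4-methylhex-4-enal | CC(C)(C)[Si](C)(C)OC/C=C(\C)CCC=O
F13 | step 5 | 2,4,4-trimethylcyclohex-2-en-1-ol (racemic) | OC1CCC(C)(C)C=C1C
F14 | step 5 | (1R)-2,4,4-trimethylcyclohex-2-en-1-yl butanoate | CCCC(=O)O[C@@H]1CCC(C)(C)C=C1C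
A1 | alternative 1 | geranyl phenyl sulfone, {[(2E)-3,7-dimethylocta-2,6-dien-1-yl]sulfonyl}benzene | CC(C)=CCC/C(C)=C/CS(=O)(=O)c1ccccc1
A2 | alternative 1 | ({[(1S)-2,6,6-trimethylcyclohex-2-en-1-yl]methyl}sulfonyl)benzene | O=S(=O)(C[C@@H]1C(C)=CCCC1(C)C)c1ccccc1
A3 | alternative 1 | (2E,6E)-8-bromo-3,7-dimethylocta-2,6-dien-1-yl acetate | CC(=O)OC/C=C(\C)CC/C=C(\C)CBr
A4 | alternative 1 | (2E,6E)-3,7-dimethyl-9-(phenylsulfonyl)-9-[(1S)-2,6,6-trimethylcyclohex-2-en-1-yl]nona-2,6-dien-1-yl acetate (both configurations at C9) | CC(=O)OC/C=C(\C)CC/C=C(\C)CC([C@@H]1C(C)=CCCC1(C)C)S(=O)(=O)c1ccccc1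
A5 | alternative 2 | (2E,6E,10E)-3,7,11,15-tetramethylhexadeca-2,6,10,14-tetraen-1-yl (9Z,12Z,15Z)-octadeca-9,12,15-trienoate (geranylgeranyl α-linolenate) | CC/C=C\C/C=C\C/C=C\CCCCCCCC(=O)OC/C=C(\C)CC/C=C(\C)CC/C=C(\C)CCC=C(C)C
A6 | alternative 2 | tert-butyldimethyl{[(2E,6E,10E)-3,7,11,15-tetramethyl-8-(phenylsulfonyl)hexadeca-2,6,10,14-tetraen-1-yl]oxy}silane (racemic at C8) | CC(C)(C)[Si](C)(C)OC/C=C(\C)CC/C=C(\C)C(C/C=C(\C)CCC=C(C)C)S(=O)(=O)c1ccccc1
A7 | alternative 3 | (3S)-3-[(3E,7E)-9-{[tert-butyl(dimethyl)silyl]oxy}-3,7-dimethylnona-3,7-dien-1-yl]-2,4,4-trimethylcyclohex-1-en-1-yl trifluoromethanesulfonate | CC(C)(C)[Si](C)(C)OC/C=C(\C)CC/C=C(\C)CC[C@@H]1C(C)=C(OS(=O)(=O)C(F)(F)F)CCC1(C)C
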